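**Retrosynthetic overview**

- Ring A is numbered as the anisole: C1 OMe, C2 OAr, C3–C5 Br, C6 H. Ring B is bought intact as 2,4-dibromophenol. The C6–H comes last, by reductive removal of a C6 amino group that first steers Br onto C3 and C5. That amine comes from a C6 carboxyl by Curtius degradation, and C4–Br is set earlier, para to the still-free C1 phenol.
- The feature the plan rests on: the vicinal pair C1–O / C2–OAr of ring A maps onto the ketone carbon and the aryloxy-bearing C4 of a 4-aryloxyacetoacetate whose ester carbon sits on C6, while C3, C4 and C5 are the three carbons of malondialdehyde.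
- Key disconnection: bonds C2–C3 and C6–C5, a formal [3+3] cyclocondensation of the bis(silyl enol ether) of methyl 4-(2,4-dibromophenoxy)acetoacetate with 1,1,3,3-tetramethoxypropane, giving a 3-aryloxysalicylate.
- The diaryl ether oxygen is therefore introduced as an alkyl aryl ether (phenoxide plus methyl 4-chloroacetoacetate), not by aryl C–O coupling. Ring A is the only ring formed (step 4).

Key step: step 4

Remark on the chemistry: enol ethers 4 and 5 are used as E/Z mixtures and adduct 7 as a diastereomer mixture, because all of these stereo-elements vanish when ring A aromatises.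

**Route**

Step 1
Reactants: 1 2,4-dibromophenol; 2 methyl 4-chloro-3-oxobutanoate (methyl 4-chloroacetoacetate)
Product: 3 methyl 4-(2,4-dibromophenoxy)-3-oxobutanoate
Conditions: NaH (2.2 equiv), THF–DMF, 0 °C → rt; aq. HCl
Reagents that add atoms: none
Why: Williamson-type SN2 etherification in which the second equivalent of NaH holds keto ester 2 as its enolate, so that the phenoxide of 1 should displace the primary, carbonyl-activated chloride faster than the keto ester condenses with itself.

Step 2
Reactants: 3 methyl 4-(2,4-dibromophenoxy)-3-oxobutanoate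
Product: 4 methyl 4-(2,4-dibromophenoxy)-3-(trimethylsilyloxy)but-2-enoate
Conditions: Me3SiCl, Et3N, toluene, rt
Reagents that add atoms: chlorotrimethylsilane, C[Si](C)(C)Cl
Why: Soft enolisation and O-silylation of the β-keto ester should give the conjugated β-silyloxy enoate, the usual first stage in preparing a 1,3-bis(silyloxy)diene.

Step 3
Reactants: 4 methyl 4-(2,4-dibromophenoxy)-3-(trimethylsilyloxy)but-2-enoate
Product: 5 1-methoxy-1,3-bis(trimethylsilyloxy)-4-(2,4-dibromophenoxy)buta-1,3-diene
Conditions: LiN(i-Pr)2, THF, −78 °C; Me3SiCl, −78 → 20 °C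
Reagents that add atoms: chlorotrimethylsilane, C[Si](C)(C)Cl
Why: Kinetic γ-deprotonation of the β-silyloxy enoate followed by O-silylation of the extended ester dienolate should give the bis(silyl enol ether); the OCH2 protons activated by the enoate are far more acidic than any ring B C–H, so one equivalent of amide base at −78 °C should leave the aryl bromides alone.

Step 4
Reactants: 5 1-methoxy-1,3-bis(trimethylsilyloxy)-4-(2,4-dibromophenoxy)buta-1,3-diene; 6 1,1,3,3-tetramethoxypropane
Product: 8 methyl 3-(2,4-dibromophenoxy)-2-hydroxybenzoate, via open-chain Mukaiyama adduct 7 (not isolated)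
Conditions: TiCl4, CH2Cl2, −78 → 20 °C; aq. HCl
Reagents that add atoms: none
Why: TiCl4 ionises one acetal of 6 to an oxocarbenium ion, which is attacked by the terminal, aryloxy-bearing carbon of diene 5 (vinylogous Mukaiyama aldol-type addition of a masked acetoacetate dianion, forming C2–C3) to give open-chain adduct 7. Ionisation of the second acetal and attack by the central carbon of the remaining β-silyloxy enoate (forming C6–C5) closes carbocyclic ring A in a 6-(enolendo)-exo-trig cyclisation. β-Elimination of the two remaining ring methoxy groups as methanol and enolisation then aromatise the ring to the salicylate, whose OH is hydrogen-bonded to the ester. The closest known reaction type is the Lewis-acid-mediated formal [3+3] cyclocondensation of 1,3-bis(silyloxy)-1,3-butadienes with 1,3-dielectrophiles such as malondialdehyde bis-acetals, which is established for 4-aryloxy dienes. No stereocentre is created. Only chemoselectivity is required: first attack through the intrinsically more nucleophilic terminal carbon, then ring closure rather than chain growth, favoured by the six-membered transition state and slow warming from −78 °C; the symmetrical dielectrophile leaves no regiochemical choice.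

Step 5
Reactants: 8 methyl 3-(2,4-dibromophenoxy)-2-hydroxybenzoate
Product: 9 methyl 5-bromo-3-(2,4-dibromophenoxy)-2-hydroxybenzoate
Conditions: Br2 (1.05 equiv), AcOH, rt
Reagents that add atoms: bromine, BrBr
Why: Electrophilic aromatic bromination under phenol control: both ortho positions of the OH are occupied, so bromine should enter para to it (C4 of ring A, also meta to the ester), while the doubly brominated ring B is too deactivated to compete.

Step 6
Reactants: 9 methyl 5-bromo-3-(2,4-dibromophenoxy)-2-hydroxybenzoate
Product: 10 methyl 5-bromo-3-(2,4-dibromophenoxy)-2-methoxybenzoate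
Conditions: MeI, K2CO3, DMF, 40 °C
Reagents that add atoms: iodomethane, CI
Why: Williamson O-methylation of the phenoxide should fix the C1 oxygen as the methyl ether of the target before the ester is opened.

Step 7
Reactants: 10 methyl 5-bromo-3-(2,4-dibromophenoxy)-2-methoxybenzoate
Product: 11 5-bromo-3-(2,4-dibromophenoxy)-2-methoxybenzoic acid
Conditions: LiOH, THF–MeOH–H2O, 50 °C; aq. HCl
Reagents that add atoms: lithium hydroxide, [Li+].[OH-]
Why: Ordinary saponification of a methyl benzoate; the aryl bromides and both aryl ethers are inert to aqueous hydroxide at this temperature.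

Step 8
Reactants: 11 5-bromo-3-(2,4-dibromophenoxy)-2-methoxybenzoic acid
Product: 14 tert-butyl N-[5-bromo-3-(2,4-dibromophenoxy)-2-methoxyphenyl]carbamate, via acyl azide 12 (not isolated), via isocyanate 13 (not isolated)
Conditions: diphenylphosphoryl azide (DPPA), Et3N, t-BuOH–toluene, 90 °C
Reagents that add atoms: diphenylphosphoryl azide, [N-]=[N+]=NP(=O)(Oc1ccccc1)Oc1ccccc1; tert-butanol, CC(C)(C)O
Why: Curtius rearrangement: the acid is converted to acyl azide 12, which loses N2 on heating with 1,2-aryl shift to isocyanate 13, and tert-butanol traps this as the Boc carbamate, so that the carbon substituent on C6 is exchanged for nitrogen.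

Step 9
Reactants: 14 tert-butyl N-[5-bromo-3-(2,4-dibromophenoxy)-2-methoxyphenyl]carbamate
Product: 15 5-bromo-3-(2,4-dibromophenoxy)-2-methoxyaniline
Conditions: CF3CO2H, CH2Cl2, rt; aq. NaHCO3
Reagents that add atoms: none
Why: Acidolytic Boc cleavage (loss of the tert-butyl cation, then decarboxylation of the carbamic acid) should free the aniline without affecting aryl bromides or ethers.

Step 10
Reactants: 15 5-bromo-3-(2,4-dibromophenoxy)-2-methoxyaniline
Product: 16 2,3,4-tribromo-5-(2,4-dibromophenoxy)-6-methoxyaniline
Conditions: N-bromosuccinimide (NBS, 2.1 equiv), DMF, 0 °C → rt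
Reagents that add atoms: N-bromosuccinimide, O=C1CCC(=O)N1Br
Why: Electrophilic aromatic bromination under amino control: the NH2 on C6 is the strongest donor, and its only free ortho (C5) and para (C3) positions are exactly the two remaining C–H bonds of ring A, each also activated by the C2 aryloxy group, whereas ring B carries two deactivating bromines.

Step 11
Reactants: 16 2,3,4-tribromo-5-(2,4-dibromophenoxy)-6-methoxyaniline
Product: 18 1,2,3-tribromo-4-(2,4-dibromophenoxy)-5-methoxybenzene, via diazonium hydrogensulfate 17 (not isolated)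
Conditions: NaNO2, H2SO4–AcOH, 0–5 °C; then 50% aq. H3PO2, 0 °C → rt
Reagents that add atoms: none
Why: Reductive deamination (hydrodediazoniation): diazotisation in sulfuric acid suits the weakly basic, fully substituted aniline, and H3PO2 reduces the diazonium ion by a radical chain to Ar–H with loss of N2, leaving C6 as the only C–H of ring A.

**Compound list**

1 | 2,4-dibromophenol | Oc1ccc(Br)cc1Br | starting material
2 | methyl 4-chloro-3-oxobutanoate | COC(=O)CC(=O)CCl | starting material
3 | methyl 4-(2,4-dibromophenoxy)-3-oxobutanoate | COC(=O)CC(=O)COc1ccc(Br)cc1Br | intermediate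
4 | methyl 4-(2,4-dibromophenoxy)-3-(trimethylsilyloxy)but-2-enoate (E/Z mixture) | COC(=O)C=C(O[Si](C)(C)C)COc1ccc(Br)cc1Br | intermediate
5 | 1-methoxy-1,3-bis(trimethylsilyloxy)-4-(2,4-dibromophenoxy)buta-1,3-diene (E/Z mixture) | COC(O[Si](C)(C)C)=CC(O[Si](C)(C)C)=COc1ccc(Br)cc1Br | intermediate
6 | 1,1,3,3-tetramethoxypropane | COC(OC)CC(OC)OC | starting material
7 | methyl 4-(2,4-dibromophenoxy)-5,7,7-trimethoxy-3-(trimethylsilyloxy)hept-2-enoate (open-chain adduct, drawn as the silyl enol ether, diastereomer mixture) | COC(=O)C=C(O[Si](C)(C)C)C(Oc1ccc(Br)cc1Br)C(OC)CC(OC)OC | intermediate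
8 | methyl 3-(2,4-dibromophenoxy)-2-hydroxybenzoate | COC(=O)c1cccc(Oc2ccc(Br)cc2Br)c1O | intermediate
9 | methyl 5-bromo-3-(2,4-dibromophenoxy)-2-hydroxybenzoate | COC(=O)c1cc(Br)cc(Oc2ccc(Br)cc2Br)c1O | intermediate
10 | methyl 5-bromo-3-(2,4-dibromophenoxy)-2-methoxybenzoate | COC(=O)c1cc(Br)cc(Oc2ccc(Br)cc2Br)c1OC | intermediate
11 | 5-bromo-3-(2,4-dibromophenoxy)-2-methoxybenzoic acid | OC(=O)c1cc(Br)cc(Oc2ccc(Br)cc2Br)c1OC | intermediate
12 | 5-bromo-3-(2,4-dibromophenoxy)-2-methoxybenzoyl azide | [N-]=[N+]=NC(=O)c1cc(Br)cc(Oc2ccc(Br)cc2Br)c1OC | intermediate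
13 | 5-bromo-1-(2,4-dibromophenoxy)-3-isocyanato-2-methoxybenzene | O=C=Nc1cc(Br)cc(Oc2ccc(Br)cc2Br)c1OC | intermediate
14 | tert-butyl N-[5-bromo-3-(2,4-dibromophenoxy)-2-methoxyphenyl]carbamate | CC(C)(C)OC(=O)Nc1cc(Br)cc(Oc2ccc(Br)cc2Br)c1OC | intermediate
15 | 5-bromo-3-(2,4-dibromophenoxy)-2-methoxyaniline | Nc1cc(Br)cc(Oc2ccc(Br)cc2Br)c1OC | intermediate
16 | 2,3,4-tribromo-5-(2,4-dibromophenoxy)-6-methoxyaniline | Nc1c(Br)c(Br)c(Br)c(Oc2ccc(Br)cc2Br)c1OC | intermediate
17 | 2,3,4-tribromo-5-(2,4-dibromophenoxy)-6-methoxybenzenediazonium hydrogensulfate | N#[N+]c1c(Br)c(Br)c(Br)c(Oc2ccc(Br)cc2Br)c1OC.OS(=O)(=O)[O-] | intermediate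
18 | 1,2,3-tribromo-4-(2,4-dibromophenoxy)-5-methoxybenzene | COc1cc(Br)c(Br)c(Br)c1Oc1ccc(Br)cc1Br | target

**Step count and risks**

Total steps: 11. Longest linear sequence: 11 steps (1 → 18).

Steps most likely to fail:

1. Step 4 (key step). The Lewis acid may strip the silyl groups from the diene and return keto ester 3, or the open-chain adduct may react with a second acetal and grow a chain instead of closing the ring. Fallback, setting out from 3 and coming back at 8, builds ring A by a base-mediated annulation followed by dehydrogenation. Keto ester 3 would undergo Michael addition to acrolein (cat. NaOMe, MeOH, −20 °C) to give methyl 2-[(2,4-dibromophenoxy)acetyl]-5-oxopentanoate F1. Intramolecular aldol condensation between the aryloxy-bearing CH2 and the aldehyde (piperidinium acetate, toluene, reflux) would give methyl 3-(2,4-dibromophenoxy)-2-oxocyclohex-3-ene-1-carboxylate F2. Dehydrogenation with DDQ (dioxane, reflux) would aromatise this to 8.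

2. Step 10. The second bromination may stall at a position flanked by bromine, or selectivity between the rings may erode and the electron-rich aniline may be oxidised once ring A is partly brominated. Fallback, setting out from 8 and coming back at 18, moves the directing nitrogen to C4 so that it activates both of its ortho positions and then becomes the C4 bromine.
   - Nitration para to the phenol (HNO3, AcOH, 0 °C) should give methyl 3-(2,4-dibromophenoxy)-2-hydroxy-5-nitrobenzoate F3.
   - O-Methylation (MeI, K2CO3, DMF) should give methyl 3-(2,4-dibromophenoxy)-2-methoxy-5-nitrobenzoate F4.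
   - Reduction (Fe, NH4Cl, EtOH–H2O, 70 °C) should give methyl 5-amino-3-(2,4-dibromophenoxy)-2-methoxybenzoate F5.
   - The para position of this amine is blocked by OMe, so NBS (DMF) should brominate only its two ortho positions (C3 and C5 of ring A) to give methyl 3-amino-2,4-dibromo-5-(2,4-dibromophenoxy)-6-methoxybenzoate F6.
   - Sandmeyer bromination (t-BuONO, CuBr2, MeCN) should give methyl 2,3,4-tribromo-5-(2,4-dibromophenoxy)-6-methoxybenzoate F7.
   - SN2 cleavage of the hindered ester (LiI, pyridine, reflux; aq. HCl) should give 2,3,4-tribromo-5-(2,4-dibromophenoxy)-6-methoxybenzoic acid F8.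
   - Ag2CO3-catalysed protodecarboxylation of this di-ortho-substituted acid (AcOH, DMSO, 120 °C) would deliver 18.

3. Step 1. Self-condensation of the chloro keto ester enolate may outrun O-alkylation by the weakly nucleophilic, ortho-hindered phenoxide. Fallback, setting out from 1 and coming back at 3, attaches the two-carbon ether unit first and then builds the keto ester by acylation. Phenol 1 would be alkylated with chloroacetic acid (aq. NaOH, reflux; HCl) to (2,4-dibromophenoxy)acetic acid F9. Activation with 1,1'-carbonyldiimidazole (THF) would give 1-[(2,4-dibromophenoxy)acetyl]imidazole F10. C-Acylation of the magnesium malonate half-ester Mg(O2CCH2CO2Me)2 (THF, rt) with decarboxylation on acidic work-up would give 3.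

**Further compounds**

F1 | step 4 | methyl 2-[(2,4-dibromophenoxy)acetyl]-5-oxopentanoate (racemic) | COC(=O)C(CCC=O)C(=O)COc1ccc(Br)cc1Br
F2 | step 4 | methyl 3-(2,4-dibromophenoxy)-2-oxocyclohex-3-ene-1-carboxylate (racemic) | COC(=O)C1CCC=C(Oc2ccc(Br)cc2Br)C1=O
F3 | step 10 | methyl 3-(2,4-dibromophenoxy)-2-hydroxy-5-nitrobenzoate | COC(=O)c1cc([N+](=O)[O-])cc(Oc2ccc(Br)cc2Br)c1O
F4 | step 10 | methyl 3-(2,4-dibromophenoxy)-2-methoxy-5-nitrobenzoate | COC(=O)c1cc([N+](=O)[O-])cc(Oc2ccc(Br)cc2Br)c1OC
F5 | step 10 | methyl 5-amino-3-(2,4-dibromophenoxy)-2-methoxybenzoate | COC(=O)c1cc(N)cc(Oc2ccc(Br)cc2Br)c1OC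
F6 | step 10 | methyl 3-amino-2,4-dibromo-5-(2,4-dibromophenoxy)-6-methoxybenzoate | COC(=O)c1c(Br)c(N)c(Br)c(Oc2ccc(Br)cc2Br)c1OC
F7 | step 10 | methyl 2,3,4-tribromo-5-(2,4-dibromophenoxy)-6-methoxybenzoate | COC(=O)c1c(Br)c(Br)c(Br)c(Oc2ccc(Br)cc2Br)c1OC
F8 | step 10 | 2,3,4-tribromo-5-(2,4-dibromophenoxy)-6-methoxybenzoic acid | OC(=O)c1c(Br)c(Br)c(Br)c(Oc2ccc(Br)cc2Br)c1OC
F9 | step 1 | (2,4-dibromophenoxy)acetic acid | OC(=O)COc1ccc(Br)cc1Br
F10 | step 1 | 1-[(2,4-dibromophenoxy)acetyl]imidazole | O=C(COc1ccc(Br)cc1Br)n1ccnc1
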